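**Plan**
- Retrosynthesis: after removal of the O-protecting groups, the benzo ring of the flavan is cut at C8–C8a, C5–C6, C7–C8 and C4a–C5, giving a dihydropyranyl diazomethyl ketone and a 3-(silyloxyethynyl)flavone.
- Enabling feature: that benzo ring is a pentasubstituted phloroglucinol-type arene (O on C5, C7 and C8a, flavone C3 on C6 between the two phenolic oxygens, CH2 on C4a). A vinylketene (C5, C4a, C8a, C8) and a siloxyalkyne (C6, C7) assemble exactly this 1-hydroxy-2-carbon-3-silyloxy pattern.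
- Forward, flavone half: the pyranone ring is closed first (diketone cyclodehydration), then C3 is iodinated, ethynylated and the acetylide oxidised to the siloxyalkyne.
- Forward, flavan half: aryl keto acid, (S)-δ-lactone, enol triflate, acyl dihydropyran, diazoketone; the flavan benzo ring is built last, in the step that joins the halves.
- Stereochemistry: the only stereocentre, flavan C2 (S), comes from asymmetric transfer hydrogenation of the aryl ketone and is carried through unchanged.

Key step: step 15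

Assumption: the target is defined only by the (S) centre at flavan C2; the flavone C3–flavan C6 axis is taken as not configurationally defined, so rotamers about it are treated as one compound.

**Route**

Step 1
Reactants: 1 2,4,6-trihydroxyacetophenone
Product: 2 1-[2,4-bis(benzyloxy)-6-hydroxyphenyl]ethan-1-one
Conditions: BnBr (2.1 equiv), K2CO3, DMF, 0 → 25 °C
Reagents that add atoms: benzyl bromide, BrCc1ccccc1
Why: Williamson etherification in which one ortho hydroxyl is held back by its hydrogen bond to the acetyl carbonyl, so alkylation should stop at the 2,4-dibenzyl ether.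

Step 2
Reactants: 2 1-[2,4-bis(benzyloxy)-6-hydroxyphenyl]ethan-1-one; 3 4-(benzyloxy)benzoyl chloride
Product: 4 1-[2,4-bis(benzyloxy)-6-hydroxyphenyl]-3-[4-(benzyloxy)phenyl]propane-1,3-dione
Conditions: LiN(SiMe3)2 (3.3 equiv), THF, −78 → −10 °C; 3, −78 → 25 °C; aq NH4Cl
Reagents that add atoms: none
Why: The lithium phenoxide–enolate is acylated at carbon by the aroyl chloride (Claisen-type acylation, the one-flask form of the Baker–Venkataraman rearrangement), the extra base holding the product as its enolate against a second acylation.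

Step 3
Reactants: 4 1-[2,4-bis(benzyloxy)-6-hydroxyphenyl]-3-[4-(benzyloxy)phenyl]propane-1,3-dione
Product: 5 5,7-bis(benzyloxy)-2-[4-(benzyloxy)phenyl]-4H-chromen-4-one
Conditions: NaOAc, AcOH, 100 °C
Reagents that add atoms: none
Why: Cyclodehydration of the o-hydroxyaryl 1,3-diketone closes the pyranone ring (phenol onto the aroyl carbonyl, then loss of water), and buffered acetic acid should spare the benzyl ethers.

Step 4
Reactants: 5 5,7-bis(benzyloxy)-2-[4-(benzyloxy)phenyl]-4H-chromen-4-one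
Product: 6 5,7-bis(benzyloxy)-2-[4-(benzyloxy)phenyl]-3-iodo-4H-chromen-4-one
Conditions: LiN(iPr)2, THF, −78 °C; I2
Reagents that add atoms: iodine, II
Why: Carbonyl-directed lithiation at C3, the only vinylic C–H next to the carbonyl, followed by iodination of the vinyllithium places the halogen by the site of deprotonation, whereas electrophilic iodination would go to C6 or C8 of ring A.

Step 5
Reactants: 6 5,7-bis(benzyloxy)-2-[4-(benzyloxy)phenyl]-3-iodo-4H-chromen-4-one; 7 ethynyltrimethylsilane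
Product: 8 5,7-bis(benzyloxy)-2-[4-(benzyloxy)phenyl]-3-[(trimethylsilyl)ethynyl]-4H-chromen-4-one
Conditions: PdCl2(PPh3)2 (cat.), CuI (cat.), Et3N, DMF, 50 °C
Reagents that add atoms: none
Why: Sonogashira coupling, for which 3-iodoflavones are established vinyl iodide partners, and the 2-aryl group blocks amine addition to the pyranone.

Step 6
Reactants: 8 5,7-bis(benzyloxy)-2-[4-(benzyloxy)phenyl]-3-[(trimethylsilyl)ethynyl]-4H-chromen-4-one
Product: 9 5,7-bis(benzyloxy)-2-[4-(benzyloxy)phenyl]-3-ethynyl-4H-chromen-4-one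
Conditions: K2CO3 (cat.), MeOH/CH2Cl2, 0 → 25 °C
Reagents that add atoms: none
Why: Methanolysis of the alkynyl C–Si bond is fast under catalytic carbonate, conditions a 2,3-disubstituted chromone should tolerate.

Step 7
Reactants: 9 5,7-bis(benzyloxy)-2-[4-(benzyloxy)phenyl]-3-ethynyl-4H-chromen-4-one
Product: 11 5,7-bis(benzyloxy)-2-[4-(benzyloxy)phenyl]-3-{[(triisopropylsilyl)oxy]ethynyl}-4H-chromen-4-one, via lithium ynolate 10 (not isolated)
Conditions: LiN(SiMe3)2, THF, −78 °C; LiOOt-Bu (from t-BuOOH and LiN(SiMe3)2), −78 → 0 °C; i-Pr3SiOTf, −78 °C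
Reagents that add atoms: tert-butyl hydroperoxide, CC(C)(C)OO; triisopropylsilyl trifluoromethanesulfonate, CC(C)[Si](OS(=O)(=O)C(F)(F)F)(C(C)C)C(C)C
Why: Acetylide oxidation in which the lithium acetylide attacks the peroxide oxygen and expels tert-butoxide to give the ynolate, which the bulky silyl triflate captures at oxygen; the amide base is non-nucleophilic toward the chromone.

Step 8
Reactants: 12 [4-(benzyloxy)phenyl]magnesium bromide (1.0 M in THF); 13 glutaric anhydride
Product: 14 5-[4-(benzyloxy)phenyl]-5-oxopentanoic acid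
Conditions: THF, −78 → 0 °C (12 added to 13); aq HCl
Reagents that add atoms: none
Why: Grignard ring opening of a cyclic anhydride at low temperature with inverse addition should stop at the keto carboxylate, and it avoids the AlCl3 of a Friedel–Crafts route, which would cleave the benzyl ether.

Step 9
Reactants: 14 5-[4-(benzyloxy)phenyl]-5-oxopentanoic acid
Product: 15 (S)-5-[4-(benzyloxy)phenyl]-5-hydroxypentanoic acid
Conditions: RuCl(p-cymene)[(S,S)-TsDPEN] (1 mol %), HCO2H/Et3N (5:2), 40 °C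
Reagents that add atoms: none
Why: Noyori–Ikariya asymmetric transfer hydrogenation of an aryl alkyl ketone, in which the (S,S)-ligand and the aryl/arene contact in the six-membered transition state direct hydride to the Re face and so set the (S) carbinol.

Step 10
Reactants: 15 (S)-5-[4-(benzyloxy)phenyl]-5-hydroxypentanoic acid
Product: 16 (S)-6-[4-(benzyloxy)phenyl]tetrahydro-2H-pyran-2-one
Conditions: EDC·HCl, DMAP (cat.), CH2Cl2, 0 → 25 °C
Reagents that add atoms: none
Why: Steglich-type lactonisation activates the carboxyl group and leaves the electron-rich benzylic C–O bond intact, so the δ-lactone should form without erosion of configuration by ionisation.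

Step 11
Reactants: 16 (S)-6-[4-(benzyloxy)phenyl]tetrahydro-2H-pyran-2-one
Product: 17 (S)-2-[4-(benzyloxy)phenyl]-3,4-dihydro-2H-pyran-6-yl trifluoromethanesulfonate
Conditions: KN(SiMe3)2, PhNTf2, THF/HMPA, −78 °C
Reagents that add atoms: N-phenylbis(trifluoromethanesulfonimide), O=S(=O)(N(c1ccccc1)S(=O)(=O)C(F)(F)F)C(F)(F)F
Why: O-sulfonylation of the kinetic potassium lactone enolate gives the ketene acetal triflate, and the benzylic C–H at the stereocentre is far too weakly acidic to be touched.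

Step 12
Reactants: 17 (S)-2-[4-(benzyloxy)phenyl]-3,4-dihydro-2H-pyran-6-yl trifluoromethanesulfonate
Product: 18 (S)-2-[4-(benzyloxy)phenyl]-N-methoxy-N-methyl-3,4-dihydro-2H-pyran-6-carboxamide
Conditions: CO (1 atm), MeNHOMe·HCl, Pd(OAc)2 (cat.), Xantphos (cat.), Et3N, DMF, 25 → 50 °C; crude 17 used at once
Reagents that add atoms: carbon monoxide, [C-]#[O+]; N,O-dimethylhydroxylamine hydrochloride, CNOC.Cl
Why: Aminocarbonylation of an enol triflate, by oxidative addition to zerovalent palladium, CO insertion and aminolysis of the acylpalladium, gives the Weinreb amide under neutral, non-acidic conditions that suit the enol ether.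

Step 13
Reactants: 18 (S)-2-[4-(benzyloxy)phenyl]-N-methoxy-N-methyl-3,4-dihydro-2H-pyran-6-carboxamide
Product: 19 1-{(S)-2-[4-(benzyloxy)phenyl]-3,4-dihydro-2H-pyran-6-yl}ethan-1-one
Conditions: MeMgBr, THF, −78 → 0 °C; aq NH4Cl
Reagents that add atoms: methylmagnesium bromide, C[Mg]Br
Why: Weinreb ketone synthesis, in which the chelated tetrahedral adduct survives until quench and so stops at the methyl ketone.

Step 14
Reactants: 19 1-{(S)-2-[4-(benzyloxy)phenyl]-3,4-dihydro-2H-pyran-6-yl}ethan-1-one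
Product: 21 1-{(S)-2-[4-(benzyloxy)phenyl]-3,4-dihydro-2H-pyran-6-yl}-2-diazoethan-1-one, via trifluoroacetyl diketone 20 (not isolated)
Conditions: LiN(SiMe3)2, THF, −78 °C; CF3CO2CH2CF3; dil. HCl work-up; MsN3, Et3N, H2O, MeCN, 25 °C
Reagents that add atoms: methanesulfonyl azide, CS(=O)(=O)N=[N+]=[N-]; 2,2,2-trifluoroethyl trifluoroacetate, O=C(OCC(F)(F)F)C(F)(F)F (atoms in 20 only)
Why: Detrifluoroacetylative diazo transfer, in which kinetic enolisation at the methyl group and trifluoroacetylation activate that carbon for diazo transfer with loss of the trifluoroacetyl group; this avoids exposing the enone to diazomethane and its dipolar cycloaddition.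

Step 15
Reactants: 21 1-{(S)-2-[4-(benzyloxy)phenyl]-3,4-dihydro-2H-pyran-6-yl}-2-diazoethan-1-one (1.3 equiv); 11 5,7-bis(benzyloxy)-2-[4-(benzyloxy)phenyl]-3-{[(triisopropylsilyl)oxy]ethynyl}-4H-chromen-4-one
Product: 26 5,7-bis(benzyloxy)-2-[4-(benzyloxy)phenyl]-3-{(2S)-2-[4-(benzyloxy)phenyl]-5-hydroxy-7-[(triisopropylsilyl)oxy]chroman-6-yl}-4H-chromen-4-one, via vinylketene 22 (not isolated), via vinylcyclobutenone 23 (not isolated), via dienylketene 24 (not isolated), via cyclohexadienone 25 (not isolated)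
Conditions: hν (420–440 nm LED), degassed ClCH2CH2Cl, 25 °C; then 80 °C
Reagents that add atoms: none
Why: Irradiation in the long-wavelength n→π* tail of the diazoketone, where the flavone should not absorb, expels N2 and drives the Wolff 1,2-shift of the dihydropyranyl carbon (C8a) to the diazo carbon (C8), giving vinylketene 22. The flavone-bearing, electron-rich carbon of the siloxyalkyne attacks the ketene carbonyl carbon in a [2+2] cycloaddition that forms C5–C6 and C7–C8 and gives cyclobutenone 23, as in the Danheiser benzannulation of unsaturated diazoketones with siloxyalkynes. Four-electron electrocyclic opening of 23, completed by warming, gives dienylketene 24, and the benzo ring closes by thermal six-electron disrotatory electrocyclisation of the ketene carbon onto the dihydropyran alkene (C4a–C5) to give cyclohexadienone 25, which tautomerises to the phenol. No stereocentre is created, and the (S) centre at C2 lies two saturated atoms from the reacting alkene and is not involved. The selectivity needed is regiochemical, the flavone landing between the new hydroxyl and the silyloxy group, and it is secured by the oxygen-induced polarisation of the siloxyalkyne against the electrophilic ketene carbon.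

Step 16
Reactants: 26 5,7-bis(benzyloxy)-2-[4-(benzyloxy)phenyl]-3-{(2S)-2-[4-(benzyloxy)phenyl]-5-hydroxy-7-[(triisopropylsilyl)oxy]chroman-6-yl}-4H-chromen-4-one
Product: 27 5,7-bis(benzyloxy)-2-[4-(benzyloxy)phenyl]-3-{(2S)-2-[4-(benzyloxy)phenyl]-5,7-dihydroxychroman-6-yl}-4H-chromen-4-one
Conditions: Bu4NF, AcOH, THF, 0 °C
Reagents that add atoms: none
Why: Fluoride cleavage of an aryl silyl ether is fast, and acetic acid buffering keeps the medium far from the acidity that could ionise the benzylic C2–O bond of the flavan.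

Step 17
Reactants: 27 5,7-bis(benzyloxy)-2-[4-(benzyloxy)phenyl]-3-{(2S)-2-[4-(benzyloxy)phenyl]-5,7-dihydroxychroman-6-yl}-4H-chromen-4-one
Product: 28 5,7-dihydroxy-3-[(2S)-5,7-dihydroxy-2-(4-hydroxyphenyl)chroman-6-yl]-2-(4-hydroxyphenyl)-4H-chromen-4-one (CNP0304187.1)
Conditions: H2 (1 atm), Pd/C (10%), THF/MeOH, 25 °C
Reagents that add atoms: none
Why: Hydrogenolysis of the four benzyl aryl ethers should be much faster than reduction of the tetrasubstituted flavone C2=C3 bond or cleavage of the cyclic benzylic C2–O bond, as in the debenzylation of protected flavan-3-ols, so the reaction is stopped after uptake of four equivalents.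

**Compound list**
1 | 2,4,6-trihydroxyacetophenone | CC(=O)c1c(O)cc(O)cc1O | starting material
2 | 1-[2,4-bis(benzyloxy)-6-hydroxyphenyl]ethan-1-one | CC(=O)c1c(O)cc(OCc2ccccc2)cc1OCc1ccccc1 | intermediate
3 | 4-(benzyloxy)benzoyl chloride | O=C(Cl)c1ccc(OCc2ccccc2)cc1 | starting material
4 | 1-[2,4-bis(benzyloxy)-6-hydroxyphenyl]-3-[4-(benzyloxy)phenyl]propane-1,3-dione | O=C(CC(=O)c1ccc(OCc2ccccc2)cc1)c1c(O)cc(OCc2ccccc2)cc1OCc1ccccc1 | intermediate
5 | 5,7-bis(benzyloxy)-2-[4-(benzyloxy)phenyl]-4H-chromen-4-one | O=c1cc(-c2ccc(OCc3ccccc3)cc2)oc2cc(OCc3ccccc3)cc(OCc3ccccc3)c12 | intermediate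
6 | 5,7-bis(benzyloxy)-2-[4-(benzyloxy)phenyl]-3-iodo-4H-chromen-4-one | O=c1c(I)c(-c2ccc(OCc3ccccc3)cc2)oc2cc(OCc3ccccc3)cc(OCc3ccccc3)c12 | intermediate
7 | ethynyltrimethylsilane | C#C[Si](C)(C)C | starting material
8 | 5,7-bis(benzyloxy)-2-[4-(benzyloxy)phenyl]-3-[(trimethylsilyl)ethynyl]-4H-chromen-4-one | C[Si](C)(C)C#Cc1c(-c2ccc(OCc3ccccc3)cc2)oc2cc(OCc3ccccc3)cc(OCc3ccccc3)c2c1=O | intermediate
9 | 5,7-bis(benzyloxy)-2-[4-(benzyloxy)phenyl]-3-ethynyl-4H-chromen-4-one | C#Cc1c(-c2ccc(OCc3ccccc3)cc2)oc2cc(OCc3ccccc3)cc(OCc3ccccc3)c2c1=O | intermediate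
10 | lithium 2-{5,7-bis(benzyloxy)-2-[4-(benzyloxy)phenyl]-4-oxo-4H-chromen-3-yl}ethynolate (not isolated) | [Li+].[O-]C#Cc1c(-c2ccc(OCc3ccccc3)cc2)oc2cc(OCc3ccccc3)cc(OCc3ccccc3)c2c1=O | intermediate
11 | 5,7-bis(benzyloxy)-2-[4-(benzyloxy)phenyl]-3-{[(triisopropylsilyl)oxy]ethynyl}-4H-chromen-4-one | O=c1c(C#CO[Si](C(C)C)(C(C)C)C(C)C)c(-c2ccc(OCc3ccccc3)cc2)oc2cc(OCc3ccccc3)cc(OCc3ccccc3)c12 | intermediate
12 | [4-(benzyloxy)phenyl]magnesium bromide | Br[Mg]c1ccc(OCc2ccccc2)cc1 | starting material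
13 | glutaric anhydride | O=C1CCCC(=O)O1 | starting material
14 | 5-[4-(benzyloxy)phenyl]-5-oxopentanoic acid | O=C(O)CCCC(=O)c1ccc(OCc2ccccc2)cc1 | intermediate
15 | (S)-5-[4-(benzyloxy)phenyl]-5-hydroxypentanoic acid | O=C(O)CCC[C@@H](c1ccc(OCc2ccccc2)cc1)O | intermediate
16 | (S)-6-[4-(benzyloxy)phenyl]tetrahydro-2H-pyran-2-one | O=C1CCC[C@@H](c2ccc(OCc3ccccc3)cc2)O1 | intermediate
17 | (S)-2-[4-(benzyloxy)phenyl]-3,4-dihydro-2H-pyran-6-yl trifluoromethanesulfonate | O=S(=O)(OC1=CCC[C@@H](c2ccc(OCc3ccccc3)cc2)O1)C(F)(F)F | intermediate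
18 | (S)-2-[4-(benzyloxy)phenyl]-N-methoxy-N-methyl-3,4-dihydro-2H-pyran-6-carboxamide | CON(C)C(=O)C1=CCC[C@@H](c2ccc(OCc3ccccc3)cc2)O1 | intermediate
19 | 1-{(S)-2-[4-(benzyloxy)phenyl]-3,4-dihydro-2H-pyran-6-yl}ethan-1-one | CC(=O)C1=CCC[C@@H](c2ccc(OCc3ccccc3)cc2)O1 | intermediate
20 | 1-{(S)-2-[4-(benzyloxy)phenyl]-3,4-dihydro-2H-pyran-6-yl}-4,4,4-trifluorobutane-1,3-dione (not isolated) | O=C(CC(=O)C(F)(F)F)C1=CCC[C@@H](c2ccc(OCc3ccccc3)cc2)O1 | intermediate
21 | 1-{(S)-2-[4-(benzyloxy)phenyl]-3,4-dihydro-2H-pyran-6-yl}-2-diazoethan-1-one | [N-]=[N+]=CC(=O)C1=CCC[C@@H](c2ccc(OCc3ccccc3)cc2)O1 | intermediate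
22 | 2-{(S)-2-[4-(benzyloxy)phenyl]-3,4-dihydro-2H-pyran-6-yl}ethen-1-one, the vinylketene (not isolated) | O=C=CC1=CCC[C@@H](c2ccc(OCc3ccccc3)cc2)O1 | intermediate
23 | 4-{(S)-2-[4-(benzyloxy)phenyl]-3,4-dihydro-2H-pyran-6-yl}-2-(tri-O-benzylflavon-3-yl)-3-[(triisopropylsilyl)oxy]cyclobut-2-en-1-one (not isolated; ring CH centre undefined) | O=C1C(c2c(-c3ccc(OCc4ccccc4)cc3)oc3cc(OCc4ccccc4)cc(OCc4ccccc4)c3c2=O)=C(O[Si](C(C)C)(C(C)C)C(C)C)C1C1=CCC[C@@H](c2ccc(OCc3ccccc3)cc2)O1 | intermediate
24 | dienylketene from ring opening of 23, ketene and dihydropyranyl groups cis on the silyloxy alkene (not isolated) | O=C=C(c1c(-c2ccc(OCc3ccccc3)cc2)oc2cc(OCc3ccccc3)cc(OCc3ccccc3)c2c1=O)/C(O[Si](C(C)C)(C(C)C)C(C)C)=C\C1=CCC[C@@H](c2ccc(OCc3ccccc3)cc2)O1 | intermediate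
25 | (2S)-2-[4-(benzyloxy)phenyl]-6-(tri-O-benzylflavon-3-yl)-7-[(triisopropylsilyl)oxy]-2,3,4,4a-tetrahydro-5H-chromen-5-one, keto tautomer of 26 (not isolated; C4a undefined) | O=C1C(c3c(-c4ccc(OCc5ccccc5)cc4)oc4cc(OCc5ccccc5)cc(OCc5ccccc5)c4c3=O)=C(O[Si](C(C)C)(C(C)C)C(C)C)C=C2O[C@H](c3ccc(OCc4ccccc4)cc3)CCC21 | intermediate
26 | 5,7-bis(benzyloxy)-2-[4-(benzyloxy)phenyl]-3-{(2S)-2-[4-(benzyloxy)phenyl]-5-hydroxy-7-[(triisopropylsilyl)oxy]chroman-6-yl}-4H-chromen-4-one | O=c1c(-c2c(O[Si](C(C)C)(C(C)C)C(C)C)cc3c(c2O)CC[C@@H](c2ccc(OCc4ccccc4)cc2)O3)c(-c2ccc(OCc3ccccc3)cc2)oc2cc(OCc3ccccc3)cc(OCc3ccccc3)c12 | intermediate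
27 | 5,7-bis(benzyloxy)-2-[4-(benzyloxy)phenyl]-3-{(2S)-2-[4-(benzyloxy)phenyl]-5,7-dihydroxychroman-6-yl}-4H-chromen-4-one | O=c1c(-c2c(O)cc3c(c2O)CC[C@@H](c2ccc(OCc4ccccc4)cc2)O3)c(-c2ccc(OCc3ccccc3)cc2)oc2cc(OCc3ccccc3)cc(OCc3ccccc3)c12 | intermediate
28 | 5,7-dihydroxy-3-[(2S)-5,7-dihydroxy-2-(4-hydroxyphenyl)chroman-6-yl]-2-(4-hydroxyphenyl)-4H-chromen-4-one | O=c1c(-c2c(O)cc3c(c2O)CC[C@@H](c2ccc(O)cc2)O3)c(-c2ccc(O)cc2)oc2cc(O)cc(O)c12 | target

**Step count and risks**

Total step count: 17. Longest linear sequence: 10 steps (steps 1–7 then 15–17, or steps 8–14 then 15–17).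

Steps most likely to fail:

1. Step 15 (benzannulation). The flavone chromophore may take up the light meant for the diazoketone, or the [2+2] addition at the congested flavonyl-bearing alkyne carbon may be slow enough for the vinylketene to dimerise or be captured by the product phenol. Fallback, from 21 and 9, returning at 26: the same four bonds are made without light in the joining event. C-silylation of 21 at the diazo carbon (i-Pr3SiOTf, i-Pr2NEt, Et2O/hexane, 0 °C) would give the silyl diazoketone F1. Its Wolff rearrangement (300 nm, benzene), now with no flavone in the flask, would give the isolable (triisopropylsilyl)vinylketene F2. Lithium ynolate 10, generated from 9 as in step 7 but left unsilylated, would then be added to F2 in THF at −78 → 25 °C. C-acylation of the ynolate by the ketene, six-electron ring closure and a 1,3-Brook shift of silicon from C8 to the C7 oxygen should give 26 itself after protonation, which continues with step 16.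

2. Step 7 (acetylide oxidation and silylation). The lithium peroxide may attack the pyranone ring, oxygen transfer to the conjugated acetylide may be incomplete, or the ynolate may be silylated at carbon. Fallback, from 9, returning at 10 and then 11: the polarity of the alkyne is reversed. PhI(OH)OTs in CH2Cl2 would convert 9 into the alkynyl(phenyl)iodonium tosylate F3. CuOTf (cat.) in MeCN should collapse this to the alkynyl tosylate F4 with loss of iodobenzene. MeLi (1 equiv, THF, −78 °C) attacks the sulfonyl sulfur of F4 and releases lithium ynolate 10, which is silylated with i-Pr3SiOTf as in the route to give 11.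

3. Step 12 (aminocarbonylation of the ketene acetal triflate). The triflate may hydrolyse back to the lactone or be protonated off palladium before CO insertion. Fallback, from 16, returning at 19: KN(SiMe3)2 and (PhO)2P(O)Cl in THF/HMPA at −78 °C would give the chromatographically stable ketene acetal diphenyl phosphate F5. Stille coupling with tributyl(1-ethoxyvinyl)stannane (Pd(PPh3)4, LiCl, THF, reflux) would give the 6-(1-ethoxyvinyl)dihydropyran F6. Brief treatment with pyridinium p-toluenesulfonate in wet acetone at 0 °C should hydrolyse the exocyclic, more basic enol ether first and give methyl ketone 19, which enters step 14.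

Further compounds
F1 | step 15 | 1-{(S)-2-[4-(benzyloxy)phenyl]-3,4-dihydro-2H-pyran-6-yl}-2-diazo-2-(triisopropylsilyl)ethan-1-one | [N-]=[N+]=C([Si](C(C)C)(C(C)C)C(C)C)C(=O)C1=CCC[C@@H](c2ccc(OCc3ccccc3)cc2)O1
F2 | step 15 | 2-{(S)-2-[4-(benzyloxy)phenyl]-3,4-dihydro-2H-pyran-6-yl}-2-(triisopropylsilyl)ethen-1-one | O=C=C([Si](C(C)C)(C(C)C)C(C)C)C1=CCC[C@@H](c2ccc(OCc3ccccc3)cc2)O1
F3 | step 7 | ({5,7-bis(benzyloxy)-2-[4-(benzyloxy)phenyl]-4-oxo-4H-chromen-3-yl}ethynyl)(phenyl)iodonium 4-methylbenzenesulfonate | O=c1c(C#C[I+]c2ccccc2)c(-c2ccc(OCc3ccccc3)cc2)oc2cc(OCc3ccccc3)cc(OCc3ccccc3)c12.Cc1ccc(S(=O)(=O)[O-])cc1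
F4 | step 7 | {5,7-bis(benzyloxy)-2-[4-(benzyloxy)phenyl]-4-oxo-4H-chromen-3-yl}ethynyl 4-methylbenzenesulfonate | Cc1ccc(S(=O)(=O)OC#Cc2c(-c3ccc(OCc4ccccc4)cc3)oc3cc(OCc4ccccc4)cc(OCc4ccccc4)c3c2=O)cc1
F5 | step 12 | (S)-2-[4-(benzyloxy)phenyl]-3,4-dihydro-2H-pyran-6-yl diphenyl phosphate | O=P(OC1=CCC[C@@H](c2ccc(OCc3ccccc3)cc2)O1)(Oc1ccccc1)Oc1ccccc1
F6 | step 12 | (S)-2-[4-(benzyloxy)phenyl]-6-(1-ethoxyvinyl)-3,4-dihydro-2H-pyran | C=C(OCC)C1=CCC[C@@H](c2ccc(OCc3ccccc3)cc2)O1
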